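## Structural features

The target, 6-hydroxy-7-methoxy-3-(3,4,5-trimethoxyphenyl)-4H-chromen-4-one, is an isoflavone. A benzene ring (ring A) is fused across C4a–C8a to a 4-pyranone (ring C), and C3 carries the 3,4,5-trimethoxyphenyl ring B through a single aryl–alkenyl bond. Ring A has a free hydroxyl on C6 and a methoxy group on C7, while C5 and C8 carry hydrogen; there is no stereocentre, so every problem is one of regiochemistry. The fragile parts are the vinylogous ester O1–C2=C3–C4=O (opened by hydroxide or alkoxide at C2, saturated by over-hydrogenation), the four aryl methyl ethers (which exclude harsh Lewis-acid deprotection), and the C6 phenol, which must stay distinct from its methylated neighbour on C7. The real difficulty is to build ring C onto a ring A whose two oxygen substituents are electronically almost alike. The key step uses the fact that O1 sits on C8a and the carbonyl carbon C4 on the adjacent C4a: an aryne spanning C4a and C8a can take up a nucleophilic oxygen and an acyl carbon in one operation. Because C5 is hydrogen in the target, nothing in the natural ring A distinguishes the two aryne carbons, so a removable bromine on C5 is needed.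

## Logic of the disconnections

19 to 18: a bromine is added on C5 and a benzyl group on O6. The bromine polarises the aryne and the benzyl ether masks the phenol through organolithium and fluoride chemistry. Both bonds (C5–Br and O–CH2Ph) are cleaved on palladium under hydrogen, so one step removes them. The forward step must spare C2=C3; a non-amine base is chosen because amines slow benzyl ether hydrogenolysis on palladium.

18 to 9 plus 14: the cuts are O1–C8a and C4–C4a, the two bonds joining ring C to adjacent carbons of ring A. This divides the molecule into two fragments of similar size and makes ring C in the convergent step. The atom mapping was checked: the triflate-bearing carbon of 9 becomes C4a, the silicon-bearing carbon becomes C8a, and the bromine beside the triflate carbon ends on C5. The forward step must deliver oxygen (not carbon) attack of the enolate, attack at C8a, a cis relation of aryloxy group and ester, and acylation faster than loss of bromide.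

9 to 5: the C–Si and O–S bonds are cut. An ortho-silyl aryl triflate comes from an ortho-halophenol by O-silylation, halogen–lithium exchange, O-to-C silyl shift and triflation. Because the ring must keep its bromine, the exchanging halogen has to be iodine. This avoids directed lithiation of a bromoarene and the cleavage of a robust carbamate. The demand is that iodine exchanges much faster than bromine.

5 to 4: the C–I bond is cut. The free hydroxyl directs an electrophile to its only open ortho position, which is also para to the benzyloxy group.

4 to 2 to 1: the aryl C–O bond is traced to an aryl–CHO bond (oxidative aryl migration) and the benzyl ether to the phenol. In 1 the bromine, the oxygen and the methoxy group are already in their final relative positions, so all ring A regiochemistry is bought.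

14 to 11 plus 12, and 11 to 10: the bond between the formyl carbon (the future C2) and the α-carbon (the future C3) is cut, which is a crossed Claisen condensation. 12 cannot enolise, 11 has one enolisable position, and the product enolate drives the equilibrium. 11 comes from 10 by esterification.

## Other disconnections considered

Alternative 1: The cut runs through C3–C4 and O1–C2. In the forward direction the enamine 4-[(E)-2-(3,4,5-trimethoxyphenyl)ethenyl]morpholine A1 would be acylated on carbon, with Et3N as base, by 2-acetoxy-5-(benzyloxy)-4-methoxybenzoyl chloride A2. Aqueous acid would then remove the acetate, and the freed phenol would add to C2 and expel morpholine, which closes ring C and gives 6-(benzyloxy)-7-methoxy-3-(3,4,5-trimethoxyphenyl)chromen-4-one A3. In its favour, the ring A substitution is fixed inside A2, so neither an auxiliary bromine nor any aryne regiochemistry is needed. On this point, and in resting on an established reaction type, the alternative is the better of the two plans. The end game from A3 (one debenzylation) is equal or slightly simpler. Against it here, A2 is a 2,4,5-trioxygenated benzoic acid derivative with three differently capped oxygens and takes several steps to make. In addition, A1 requires 11 to be brought to the aldehyde oxidation level, where arylacetaldehydes self-condense readily. In comparison, the mechanism is conventional polar chemistry and safer. Step economy is expected to be equal at best and probably worse, because the chosen plan buys the whole ring A pattern in 1.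

Alternative 2: Only C4–C4a is cut. The acid (Z)-3-(4-isopropoxy-3-methoxyphenoxy)-2-(3,4,5-trimethoxyphenyl)acrylic acid A4 would be ionised to its acylium ion in P2O5/MeSO3H. Intramolecular Friedel–Crafts attack by the aryloxy ring would then close ring C and give 6-isopropoxy-7-methoxy-3-(3,4,5-trimethoxyphenyl)chromen-4-one A5. In its favour are cheap reagents, the absence of organometallic or fluoride chemistry, and a known type of chromone closure. The attacked carbon of A4 is para to the methoxy group and the other ortho site is flanked by two oxygens, so the regiochemistry is as good as in the chosen plan without a bromine (equal, with better atom economy). Against it here, A4 needs the same cis relation of aryloxy group and carboxyl as the chosen key step, so this problem is equal. The strongly acidic medium threatens the enol ether and the electron-rich trimethoxyphenyl ring (sulfonation, demethylation) and may cleave the isopropyl ether early. Taking A5 to the target requires a boron halide beside four methyl ethers, which is less selective than hydrogenolysis; here the chosen plan is better. In comparison, the step count is comparable. The O–aryl bond of A4 must be made in a separate step, so the key step forms one bond where the chosen one forms two.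

Alternative 3: The cut is C2–C3. The diazoketone 1-[5-(benzyloxy)-2,4-dimethoxyphenyl]-2-diazo-2-(3,4,5-trimethoxyphenyl)ethan-1-one A6 would lose dinitrogen on Rh2(OAc)4 (divalent rhodium). The resulting rhodium carbenoid at the future C3 would insert into a C–H bond of the neighbouring methoxy group and close ring C as racemic 6-(benzyloxy)-7-methoxy-3-(3,4,5-trimethoxyphenyl)chroman-4-one A7. In its favour are neutral conditions, a ring A pattern fixed by the ketone precursor of A6 (better than the chosen plan in not needing a directing bromine), and a donor/acceptor carbenoid that is comparatively selective. Against it here, the insertion that closes a six-membered ring through a methoxy C–H bond competes with attack on the methoxy oxygen (oxonium ylide, then 1,2-shift to a five-membered ring) and with Wolff rearrangement. Moreover, A7 is at the wrong oxidation level and carries a stereocentre at C3 that must be erased by dehydrogenation to A3 before debenzylation. In comparison, two steps follow the key step instead of one, and A6 itself needs a deoxybenzoin and a diazo transfer. Step economy is therefore worse, although the individual reaction type is better documented than the chosen annulation.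

Key step: step 7

Remark: 14 is drawn as its hydrogen-bonded Z enol; it equilibrates with the aldehyde tautomer, and both give the same enolate. Chromone numbering (C4a, C5, C8a) is used for ring A carbons where bonds are discussed.

Step 1
Reactants: 1 2-bromo-3-hydroxy-4-methoxybenzaldehyde
Product: 2 3-(benzyloxy)-2-bromo-4-methoxybenzaldehyde
Conditions: BnBr, K2CO3, DMF, 50 °C
Reagents that add atoms: benzyl bromide, BrCc1ccccc1
Why: Williamson ether synthesis; the phenoxide of 1 displaces bromide from benzyl bromide (SN2), and the aldehyde and aryl bromide are inert to carbonate.

Step 2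
Reactants: 2 3-(benzyloxy)-2-bromo-4-methoxybenzaldehyde
Product: 4 3-(benzyloxy)-2-bromo-4-methoxyphenol, via aryl formate 3 (not isolated)
Conditions: mCPBA, CH2Cl2, 40 °C; aq. NaHCO3 wash; then K2CO3 (cat.), MeOH, rt
Reagents that add atoms: 3-chloroperoxybenzoic acid, OOC(=O)c1cccc(Cl)c1
Why: Baeyer–Villiger (Dakin-type) oxidation; the para methoxy group makes the aryl group migrate in preference to hydrogen, and the resulting formate 3 is methanolysed to the phenol. Benzyl ether and aryl bromide are stable to peracid.

Step 3
Reactants: 4 3-(benzyloxy)-2-bromo-4-methoxyphenol
Product: 5 3-(benzyloxy)-2-bromo-6-iodo-4-methoxyphenol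
Conditions: NIS, TsOH·H2O (cat.), MeCN, 0 °C to rt
Reagents that add atoms: N-iodosuccinimide, O=C1CCC(=O)N1I
Why: Electrophilic aromatic iodination; the free hydroxyl directs to its only open ortho position, which is also para to the benzyloxy group, whereas the other free carbon is meta to the hydroxyl.

Step 4
Reactants: 5 3-(benzyloxy)-2-bromo-6-iodo-4-methoxyphenol
Product: 9 3-(benzyloxy)-2-bromo-4-methoxy-6-(trimethylsilyl)phenyl trifluoromethanesulfonate, via trimethylsilyl ether 6 (not isolated), via aryllithium 7 (not isolated), via lithium phenolate 8 (not isolated)
Conditions: HMDS, THF, 65 °C, evaporate; n-BuLi (1.05 equiv), THF, −100 °C; then Tf2O, −100 °C to rt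
Reagents that add atoms: hexamethyldisilazane, C[Si](C)(C)N[Si](C)(C)C; trifluoromethanesulfonic anhydride, O=S(=O)(OS(=O)(=O)C(F)(F)F)C(F)(F)F
Why: O-silylation, iodine–lithium exchange, 1,3 O-to-C silyl shift (retro-Brook rearrangement) and O-triflation, the standard sequence to ortho-silyl aryl triflates. Iodide exchanges far faster than bromide at −100 °C, and aryllithium 7 is trapped intramolecularly by silicon before halogens can scramble.

Step 5
Reactants: 10 3,4,5-trimethoxyphenylacetic acid
Product: 11 methyl 3,4,5-trimethoxyphenylacetate
Conditions: MeOH, H2SO4 (cat.), reflux
Reagents that add atoms: methanol, CO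
Why: Fischer esterification, driven by the large excess of methanol.

Step 6
Reactants: 11 methyl 3,4,5-trimethoxyphenylacetate; 12 methyl formate
Product: 14 methyl (Z)-3-hydroxy-2-(3,4,5-trimethoxyphenyl)acrylate, via sodium enolate 13 (not isolated)
Conditions: NaH, MeOH (cat.), THF, 0 °C to rt; then 1 M HCl, 0 °C
Reagents that add atoms: none
Why: Crossed Claisen condensation (C-formylation); 12 cannot enolise and deprotonation of the product to 13 drives the equilibrium. Acidification gives the Z enol, held by a hydrogen bond to the ester carbonyl.

Step 7
Reactants: 9 3-(benzyloxy)-2-bromo-4-methoxy-6-(trimethylsilyl)phenyl trifluoromethanesulfonate; 14 methyl (Z)-3-hydroxy-2-(3,4,5-trimethoxyphenyl)acrylate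
Product: 18 6-(benzyloxy)-5-bromo-7-methoxy-3-(3,4,5-trimethoxyphenyl)chromen-4-one, via cesium enolate 15 (not isolated), via aryne 16 (not isolated), via arylcesium adduct 17 (not isolated)
Conditions: 14 (1.5 equiv), Cs2CO3, THF, rt; then CsF, 9 added over 6 h, THF, 65 °C
Reagents that add atoms: none
Why: Proposed new method: fluoride attacks the silicon of 9 and triflate leaves from the neighbouring carbon, which gives aryne 16 across the future C4a and C8a; the oxygen of cesium enolate 15 adds to C8a, and the aryl anion left on C4a (17) attacks the cis ester carbonyl and expels methoxide, so that O1–C8a and C4–C4a form in one flask. The closest known reaction type is the fluoride-induced annulation of arynes with salicylate esters to xanthones, from which CsF in THF at 65 °C is taken; the new element is that the enolate of a formyl ester takes the place of the phenoxide. Ring C closes by 6-exo-trig acyl substitution of the aryl anion on the ester through a six-membered transition state, and no stereocentre is formed. The site of attack is set by the bromine on C5: its inductive pull distorts the aryne so that the nucleophile enters at the remote carbon (C8a) and the charge builds up next to bromine (C4a), an effect that the benzyloxy group meta to C4a supports. Oxygen attack is expected over carbon attack because the α-carbon is fully substituted and carries an aryl group and because enolates of α-aryl formyl esters are known to be alkylated and sulfonylated on oxygen; carbon attack would end in insertion into the C–CHO bond. The Z relation between aryloxy group and ester that ring closure needs is not simply inherited from the enol, because the enolate can rotate about C2–C3; THF without crown ether or dipolar co-solvent is therefore chosen, so that Cs+ stays as a contact ion pair bridging both oxygens and holds the U-shaped form. Slow addition of 9 to an excess of 15 keeps the aryne scarce, so that released methoxide and the product do not compete for it, and the intramolecular acylation is expected to outrun loss of bromide from 17.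

Step 8
Reactants: 18 6-(benzyloxy)-5-bromo-7-methoxy-3-(3,4,5-trimethoxyphenyl)chromen-4-one
Product: 19 6-hydroxy-7-methoxy-3-(3,4,5-trimethoxyphenyl)-4H-chromen-4-one
Conditions: H2 (1 atm), 10% Pd/C, NaOAc, EtOAc–MeOH, rt
Reagents that add atoms: none
Why: Catalytic hydrogenolysis cleaves the aryl C–Br bond and the benzyl ether in one operation, with NaOAc taking up HBr; an amine base is avoided because amines slow benzyl ether cleavage on palladium. At 1 atm and rt the conjugated C2=C3 bond should survive if the reaction is stopped at full conversion.

## Compound list

1 | 2-bromo-3-hydroxy-4-methoxybenzaldehyde | COc1ccc(C=O)c(Br)c1O | starting material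
2 | 3-(benzyloxy)-2-bromo-4-methoxybenzaldehyde | COc1ccc(C=O)c(Br)c1OCc1ccccc1 | intermediate
3 | 3-(benzyloxy)-2-bromo-4-methoxyphenyl formate | COc1ccc(OC=O)c(Br)c1OCc1ccccc1 | intermediate
4 | 3-(benzyloxy)-2-bromo-4-methoxyphenol | COc1ccc(O)c(Br)c1OCc1ccccc1 | intermediate
5 | 3-(benzyloxy)-2-bromo-6-iodo-4-methoxyphenol | COc1cc(I)c(O)c(Br)c1OCc1ccccc1 | intermediate
6 | [3-(benzyloxy)-2-bromo-6-iodo-4-methoxyphenoxy]trimethylsilane | COc1cc(I)c(O[Si](C)(C)C)c(Br)c1OCc1ccccc1 | intermediate
7 | [4-(benzyloxy)-3-bromo-5-methoxy-2-(trimethylsilyloxy)phenyl]lithium | COc1cc([Li])c(O[Si](C)(C)C)c(Br)c1OCc1ccccc1 | intermediate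
8 | lithium 3-(benzyloxy)-2-bromo-4-methoxy-6-(trimethylsilyl)phenolate | [Li+].[O-]c1c(Br)c(OCc2ccccc2)c(OC)cc1[Si](C)(C)C | intermediate
9 | 3-(benzyloxy)-2-bromo-4-methoxy-6-(trimethylsilyl)phenyl trifluoromethanesulfonate | C[Si](C)(C)c1cc(OC)c(OCc2ccccc2)c(Br)c1OS(=O)(=O)C(F)(F)F | intermediate
10 | 3,4,5-trimethoxyphenylacetic acid | COc1cc(CC(=O)O)cc(OC)c1OC | starting material
11 | methyl 3,4,5-trimethoxyphenylacetate | COC(=O)Cc1cc(OC)c(OC)c(OC)c1 | intermediate
12 | methyl formate | COC=O | starting material
13 | sodium (Z)-3-methoxy-3-oxo-2-(3,4,5-trimethoxyphenyl)prop-1-en-1-olate | COC(=O)/C(c1cc(OC)c(OC)c(OC)c1)=C\[O-].[Na+] | intermediate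
14 | methyl (Z)-3-hydroxy-2-(3,4,5-trimethoxyphenyl)acrylate | COC(=O)/C(c1cc(OC)c(OC)c(OC)c1)=C\O | intermediate
15 | cesium (Z)-3-methoxy-3-oxo-2-(3,4,5-trimethoxyphenyl)prop-1-en-1-olate | COC(=O)/C(c1cc(OC)c(OC)c(OC)c1)=C\[O-].[Cs+] | intermediate
16 | 4-(benzyloxy)-3-bromo-5-methoxybenzyne (4-(benzyloxy)-3-bromo-5-methoxy-1,2-didehydrobenzene) | BrC1=C(OCc2ccccc2)C(OC)=CC#C1 | intermediate
17 | methyl (Z)-3-[4-(benzyloxy)-3-bromo-2-cesio-5-methoxyphenoxy]-2-(3,4,5-trimethoxyphenyl)acrylate | COC(=O)/C(c1cc(OC)c(OC)c(OC)c1)=C\Oc1cc(OC)c(OCc2ccccc2)c(Br)c1[Cs] | intermediate
18 | 6-(benzyloxy)-5-bromo-7-methoxy-3-(3,4,5-trimethoxyphenyl)chromen-4-one | COc1cc2occ(-c3cc(OC)c(OC)c(OC)c3)c(=O)c2c(Br)c1OCc1ccccc1 | intermediate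
19 | 6-hydroxy-7-methoxy-3-(3,4,5-trimethoxyphenyl)-4H-chromen-4-one | COc1cc2occ(-c3cc(OC)c(OC)c(OC)c3)c(=O)c2cc1O | target

## Step count and least certain steps

Total: 8 steps. Longest linear sequence: 6 steps (steps 1, 2, 3, 4, 7, 8); steps 5 and 6 form the short second branch.

Step 7 (key step, proposed new method). Three processes can divert it. The first is arylation of the enolate on carbon, followed by insertion of the aryne into the C–CHO bond. The second is O-arylation through the extended form of the enolate, which leaves the aryl anion unable to reach the ester so that it is quenched by a proton. The third is loss of bromide from the ortho-bromoaryl anion before acylation. The fallback uses the established deoxybenzoin route. It sets out from 10 and returns at 19. Acid 10 would acylate purchased 2-methoxybenzene-1,4-diol F1 in BF3·OEt2 at 80 °C (Friedel–Crafts acylation, expected para to the methoxy group and ortho to a hydroxyl) to give 1-(2,5-dihydroxy-4-methoxyphenyl)-2-(3,4,5-trimethoxyphenyl)ethan-1-one F2. One-carbon ring closure of F2 with DMF, BF3·OEt2 and MeSO2Cl at 70 °C should give 19 directly, with no bromine or benzyl group to remove.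

Step 4. The most likely failures are competing bromine–lithium exchange or halogen scrambling between aryllithium and aryl halide, and incomplete silyl migration before triflation. The fallback replaces halogen–metal exchange by directed deprotonation; it sets out from 4 and returns at 9. Carbamoylation of 4 (ClCONEt2, K2CO3, MeCN, reflux) would give 3-(benzyloxy)-2-bromo-4-methoxyphenyl N,N-diethylcarbamate F3. Lithium 2,2,6,6-tetramethylpiperidide with TMSCl present in the flask (THF, −78 °C) should silylate the only position ortho to the carbamate without touching the bromide, giving 3-(benzyloxy)-2-bromo-4-methoxy-6-(trimethylsilyl)phenyl N,N-diethylcarbamate F4. Reductive carbamate cleavage with Cp2Zr(H)Cl in THF at rt would give 3-(benzyloxy)-2-bromo-4-methoxy-6-(trimethylsilyl)phenol F5. Tf2O and pyridine in CH2Cl2 at 0 °C would then convert F5 into 9.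

Step 8. The risks are saturation of the C2=C3 bond by over-hydrogenation, or stalling of one of the two cleavages as bromide accumulates on the catalyst. The fallback separates the two cleavages and avoids hydrogen gas; it sets out from 18 and returns at 19. BCl3 with pentamethylbenzene in CH2Cl2 at −78 °C would remove the benzyl group to give 5-bromo-6-hydroxy-7-methoxy-3-(3,4,5-trimethoxyphenyl)chromen-4-one F6. Homogeneous hydrodebromination of F6 (Pd(OAc)2 and PPh3, which give zerovalent palladium in the flask, with HCO2H and Et3N in DMF at 60 °C) would then give 19 without touching the enone.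

Step 6. The risks are self-condensation of 11, incomplete formylation, and loss of the formyl group during acidic work-up or chromatography. The fallback replaces the Claisen condensation by aminomethylenation; it sets out from 11 and returns at 14. Heating 11 with N,N-dimethylformamide dimethyl acetal at 110 °C would give methyl (E)-3-(dimethylamino)-2-(3,4,5-trimethoxyphenyl)acrylate F7 (double-bond geometry not controlled and of no consequence). Hydrolysis of F7 with 1 M HCl in THF at rt would give 14.

## Further compounds

F1 | step 7 | 2-methoxybenzene-1,4-diol | COc1cc(O)ccc1O
F2 | step 7 | 1-(2,5-dihydroxy-4-methoxyphenyl)-2-(3,4,5-trimethoxyphenyl)ethan-1-one | COc1cc(O)c(C(=O)Cc2cc(OC)c(OC)c(OC)c2)cc1O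
F3 | step 4 | 3-(benzyloxy)-2-bromo-4-methoxyphenyl N,N-diethylcarbamate | CCN(CC)C(=O)Oc1ccc(OC)c(OCc2ccccc2)c1Br
F4 | step 4 | 3-(benzyloxy)-2-bromo-4-methoxy-6-(trimethylsilyl)phenyl N,N-diethylcarbamate | CCN(CC)C(=O)Oc1c([Si](C)(C)C)cc(OC)c(OCc2ccccc2)c1Br
F5 | step 4 | 3-(benzyloxy)-2-bromo-4-methoxy-6-(trimethylsilyl)phenol | COc1cc([Si](C)(C)C)c(O)c(Br)c1OCc1ccccc1
F6 | step 8 | 5-bromo-6-hydroxy-7-methoxy-3-(3,4,5-trimethoxyphenyl)chromen-4-one | COc1cc2occ(-c3cc(OC)c(OC)c(OC)c3)c(=O)c2c(Br)c1O
F7 | step 6 | methyl (E)-3-(dimethylamino)-2-(3,4,5-trimethoxyphenyl)acrylate | COC(=O)/C(c1cc(OC)c(OC)c(OC)c1)=C/N(C)C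
A1 | alternative 1 | 4-[(E)-2-(3,4,5-trimethoxyphenyl)ethenyl]morpholine | COc1cc(/C=C/N2CCOCC2)cc(OC)c1OC
A2 | alternative 1 | 2-acetoxy-5-(benzyloxy)-4-methoxybenzoyl chloride | CC(=O)Oc1cc(OC)c(OCc2ccccc2)cc1C(Cl)=O
A3 | alternative 1 | 6-(benzyloxy)-7-methoxy-3-(3,4,5-trimethoxyphenyl)chromen-4-one | COc1cc2occ(-c3cc(OC)c(OC)c(OC)c3)c(=O)c2cc1OCc1ccccc1
A4 | alternative 2 | (Z)-3-(4-isopropoxy-3-methoxyphenoxy)-2-(3,4,5-trimethoxyphenyl)acrylic acid | OC(=O)/C(c1cc(OC)c(OC)c(OC)c1)=C\Oc1ccc(OC(C)C)c(OC)c1
A5 | alternative 2 | 6-isopropoxy-7-methoxy-3-(3,4,5-trimethoxyphenyl)chromen-4-one | COc1cc2occ(-c3cc(OC)c(OC)c(OC)c3)c(=O)c2cc1OC(C)C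
A6 | alternative 3 | 1-[5-(benzyloxy)-2,4-dimethoxyphenyl]-2-diazo-2-(3,4,5-trimethoxyphenyl)ethan-1-one | COc1cc(OC)c(OCc2ccccc2)cc1C(=O)C(=[N+]=[N-])c1cc(OC)c(OC)c(OC)c1
A7 | alternative 3 | racemic 6-(benzyloxy)-7-methoxy-3-(3,4,5-trimethoxyphenyl)chroman-4-one | COc1cc2OCC(c3cc(OC)c(OC)c(OC)c3)C(=O)c2cc1OCc1ccccc1
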